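## The problem

Ocophyllal B (7) is a fully aromatic benzofuran: a benzo ring and a furan ring share the C3a–C7a bond. C2 carries a 3,4,5-trimethoxyphenyl group, C3 a methyl group, C5 a formyl group and C7 a methoxy group. The molecule has no stereocentre, so the task is purely regiochemical. The furan ring has to be closed with the aryl group on C2 and the methyl on C3, not the reverse. The benzo ring has to carry the methoxy group ortho and the aldehyde para to O1. Any stereocentre met on the way to the furan ring disappears on aromatisation, so it can control nothing and racemic intermediates suffice. The fragile group is the free aryl aldehyde, which would not survive organomagnesium or organolithium reagents, hydride donors or strong oxidants. Carbanion chemistry therefore has to be finished before the aldehyde-bearing ring enters, or the aldehyde has to be masked. The electron-rich trimethoxyphenyl ring also makes any leaving group on the carbon next to it prone to ionisation. The feature that opens a short route is the chain C2–C3–CH3 with O1 on C2 and C3a on C3. This chain is a 1-aryl allyl unit hung on a phenol oxygen, whose internal vinyl carbon becomes C3 and whose terminal carbon becomes the methyl group once the future C3a carries a halogen. The pattern of O1, C7 methoxy, C5 formyl and a C3a iodine is exactly that of commercial 5-iodovanillin (4).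

## Retrosynthesis

From 7 to 6. No skeletal bond is cut. The C2=C3 double bond of 7 is moved to the exocyclic position, giving the 3-methylidene-2,3-dihydrobenzofuran 6. This tautomer is the primary product of a Heck ring closure, and its conversion to 7 is driven by the gain of furan aromaticity. The forward reaction only has to shift a double bond, and the Heck conditions themselves should do this.

From 6 to 5. The C3–C3a bond is cut, which opens the furan ring and leads to the ortho-iodoaryl 1-aryl allyl ether 5. Three neighbouring cuts were weighed against it.
- An acid cyclodehydration of an alpha-aryloxy ketone would also form C3–C3a, but by electrophilic attack on a benzo ring deactivated by the aldehyde.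
- A cut of the C2–aryl bond needs a preformed 3-methylbenzofuran and a cross-coupling.
- A cut of O1–C2 needs an ortho-alkynyl or ortho-acyl phenol that is no easier to make.

The Heck cut takes its regiochemistry from the iodine of 4, is indifferent to the electronic character of the benzo ring and tolerates the free aldehyde. Precursor 5 has no furan ring and is an ether of two simple pieces. The forward reaction must close 5-exo, not 6-endo, and palladium must insert into the carbon–iodine bond before it ionises the allylic aryl ether.

From 5 to 3 and 4. The bond between the phenol oxygen and the benzylic, allylic carbon is cut, giving the allylic alcohol 3 and 5-iodovanillin 4. The ether must be the branched isomer. Alkylation of the phenoxide with an allylic halide would drift to the linear isomer, so the bond is best made by Mitsunobu displacement at the carbinol carbon. The conditions are neutral and suit an acidic phenol that carries an aldehyde. The forward reaction must attack the carbinol carbon and not the vinyl terminus.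

From 3 to 1 and 2. The bond between the carbinol carbon and the vinyl group is cut, giving 3,4,5-trimethoxybenzaldehyde 1 and vinylmagnesium bromide 2, both commercial. This is the only carbanion step, and it is placed before the aldehyde of 4 enters, so no protecting group is needed anywhere.

## Roads not taken

Alternative 1: The C3–CH3 bond and the bond from C2 to the trimethoxyphenyl ring are cut together.
- Forward key step: 2-(7-methoxy-1-benzofuran-5-yl)-1,3-dioxolane A1 would be lithiated at C2 and added to the pinacol boronic ester A2 of the aryl group. Methyl triflate A3 would then alkylate C3 of the borate while the aryl group shifts from boron to C2, giving the 2-boryl-2,3-dihydrobenzofuran A4 with aryl trans to methyl.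
- Merits: the route is convergent and modular. Aryl group and C3 substituent can both be varied at the last carbon–carbon bond-forming stage, and no labile allylic aryl ether is involved.
- Weak points: A1 must first be built over several steps. The aldehyde must be masked against the organolithium. A4 is not aromatic, so the carbon–boron bond must be oxidised, the hemiketal dehydrated and the acetal removed. Alkylative 1,2-migration of this kind is best established for indole-derived borates, and a benzofuran borate with a methyl electrophile is less secure.
- Comparison: for a series of analogues this road would be the better one. The chosen plan sets against it three steps from commercial materials, no protecting group and direct arrival at the aromatic oxidation level.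

Alternative 2: The benzo ring is taken apart at C7–C6, C5–C4 and C4–C3a.
- Forward key step: a Dötz benzannulation. The pentacarbonylchromium carbene complex A5 (zerovalent chromium, with a methoxy group and a 4-methyl-5-aryl-2-furyl group on the carbene carbon) would combine with 3,3-diethoxyprop-1-yne A6 and one carbonyl ligand to give the benzofuran-4-ol A7.
- Merits: the substitution pattern of the benzo ring is fixed by the mechanism, with the alkyne substituent next to the new phenol and the methoxy group on the former carbene carbon. The route would be attractive if congeners oxygenated at C4 were wanted.
- Weak points: the C4 hydroxyl of A7 is not in the target and costs two more steps (sulfonylation and reduction), followed by acetal hydrolysis. The trisubstituted furan behind A5 needs its own multistep synthesis. Chromium is used in stoichiometric amount.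
- Comparison: this road builds a benzo ring that the chosen plan buys complete as 4. It is better only in that it needs no aryl halide. The chosen plan offers a catalytic metal step and no redox corrections.

Alternative 3: The C2–C3 and O1–C2 bonds are cut in a 4+1 sense.
- Forward key step: base would release an ethylidene ortho-quinone methide from the sulfone A8. The ylide of the benzylsulfonium salt A9 would add to it at the future C3, and the phenoxide would then displace the neutral sulfide at C2, giving the trans-2,3-dihydrobenzofuran ester A10.
- Merits: the reaction is metal-free, mild and convergent. It avoids any palladium–allyl chemistry, and it would be the better route to the dihydro neolignans that keep the two stereocentres.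
- Weak points: A10 is at the wrong oxidation level in two places. The dihydrofuran must be dehydrogenated and the ester taken to the aldehyde by reduction and re-oxidation. Two stereocentres are set only to be erased, and A8 needs several steps of its own.
- Comparison: this road is more robust at the ring-forming event, since nothing in it resembles the ionisable ether 5. The chosen plan sets against that its brevity and the fact that its key step delivers 7 itself.

Key step: step 3

Assumption: alcohol 3 and ether 5 are used as racemates. Their single stereocentre becomes the sp2 carbon C2 of 7, so its configuration has no bearing on the outcome.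

## Route

Step 1
Reactants: 1 3,4,5-trimethoxybenzaldehyde; 2 vinylmagnesium bromide
Product: 3 rac-1-(3,4,5-trimethoxyphenyl)prop-2-en-1-ol
Conditions: THF, −20 → 0 °C; then pH 7 aqueous buffer
Reagents that add atoms: none
Why: Grignard 1,2-addition to a non-enolisable aryl aldehyde; the carbinol stereocentre forms without control and the racemate is carried on, since this centre ends as the sp2 carbon C2 of 7. The neutral quench protects the ionisable allylic alcohol.

Step 2
Reactants: 3 rac-1-(3,4,5-trimethoxyphenyl)prop-2-en-1-ol; 4 5-iodovanillin (4-hydroxy-3-iodo-5-methoxybenzaldehyde)
Product: 5 rac-3-iodo-5-methoxy-4-{[1-(3,4,5-trimethoxyphenyl)prop-2-en-1-yl]oxy}benzaldehyde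
Conditions: PPh3, DIAD, THF, 0 °C → rt
Reagents that add atoms: none
Why: Mitsunobu etherification; the acidic phenol 4 (estimated pKa near 7) protonates the betaine and its phenoxide displaces the oxyphosphonium group of 3 by SN2 with inversion at the carbinol carbon, which keeps the ether branched and racemic. The neutral conditions leave the aryl aldehyde and the aryl iodide untouched.

Step 3
Reactants: 5 rac-3-iodo-5-methoxy-4-{[1-(3,4,5-trimethoxyphenyl)prop-2-en-1-yl]oxy}benzaldehyde
Product: 7 ocophyllal B [7-methoxy-3-methyl-2-(3,4,5-trimethoxyphenyl)-1-benzofuran-5-carbaldehyde], via 3-methylidene-2,3-dihydrobenzofuran 6 (not isolated)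
Conditions: Pd(OAc)2 (5 mol%), Na2CO3, n-Bu4NCl, DMF, 80 °C
Reagents that add atoms: none
Why: Pd(OAc)2 is reduced in the flask to zerovalent palladium, which inserts into the carbon–iodine bond of 5. The resulting arylpalladium iodide of divalent palladium adds syn across the vinyl group in a 5-exo-trig closure that joins C3a to the internal alkene carbon (the C3–C3a bond, closing the furan ring) and leaves palladium on the terminal carbon. The only beta-hydrogen is the one on C3, so syn beta-hydride elimination gives the exocyclic alkene 6. Re-addition of the palladium hydride with hydrogen going to the methylene carbon and elimination of the C2 hydrogen, or carbonate-mediated prototropy of the benzylic, allylic, oxygen-bearing C2–H, moves the double bond into the ring; the gain of furan aromaticity makes this irreversible and turns the former terminal vinyl carbon into the C3 methyl group of 7. The closest known reaction type is the phosphine-free intramolecular Heck cyclisation of ortho-iodoaryl allyl ethers to 3-methylbenzofurans with Pd(OAc)2, a carbonate base and a tetraalkylammonium chloride in DMF. No stereocentre is created: the C2 centre of 5 persists in 6 and is erased on aromatisation. Two selectivities are needed: 5-exo over 6-endo closure, secured by the one-atom O–CH tether, which lets the aryl–palladium bond reach only the internal alkene carbon in a coplanar syn arrangement; and insertion into the carbon–iodine bond ahead of ionisation of the allylic aryl ether, secured by the fast oxidative addition of an aryl iodide and by ligand-free, chloride-stabilised palladium, which is a poor catalyst for allyl ionisation. The free aldehyde is inert to these weakly basic conditions.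

## Compound list

1 | 3,4,5-trimethoxybenzaldehyde | COc1cc(C=O)cc(OC)c1OC | starting material
2 | vinylmagnesium bromide | C=C[Mg]Br | starting material
3 | rac-1-(3,4,5-trimethoxyphenyl)prop-2-en-1-ol (racemate; (R) enantiomer drawn) | C=C[C@@H](O)c1cc(OC)c(OC)c(OC)c1 | intermediate
4 | 5-iodovanillin (4-hydroxy-3-iodo-5-methoxybenzaldehyde) | COc1cc(C=O)cc(I)c1O | starting material
5 | rac-3-iodo-5-methoxy-4-{[1-(3,4,5-trimethoxyphenyl)prop-2-en-1-yl]oxy}benzaldehyde (racemate; (S) enantiomer drawn) | C=C[C@H](Oc1c(I)cc(C=O)cc1OC)c1cc(OC)c(OC)c(OC)c1 | intermediate
6 | rac-7-methoxy-3-methylidene-2-(3,4,5-trimethoxyphenyl)-2,3-dihydro-1-benzofuran-5-carbaldehyde (racemate; (2R) enantiomer drawn; not isolated) | C=C1c2cc(C=O)cc(OC)c2O[C@@H]1c1cc(OC)c(OC)c(OC)c1 | intermediate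
7 | ocophyllal B, 7-methoxy-3-methyl-2-(3,4,5-trimethoxyphenyl)-1-benzofuran-5-carbaldehyde (no stereocentre) | COc1cc(-c2oc3c(OC)cc(C=O)cc3c2C)cc(OC)c1OC | target

## Step count and risks

Total step count: 3. Longest linear sequence: 3 steps (1 → 3 → 5 → 7). Fragment 4 enters in step 2.

Step 3 (key step).
- Most likely failure: zerovalent palladium ionises the allylic carbon–oxygen bond of 5 instead of inserting into the carbon–iodine bond. The aryloxy group, a good leaving group because of the para aldehyde, is then lost or shifts to the vinyl terminus. A second failure is incomplete migration of the double bond into the ring.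
- Fallback: the same C3–C3a bond is made by a radical, which cannot ionise the ether. Setting out from 5, Bu3SnH with AIBN in toluene at 80 °C should generate the aryl radical, which closes 5-exo onto the internal vinyl carbon. Hydrogen transfer to the primary radical gives rac-7-methoxy-3-methyl-2-(3,4,5-trimethoxyphenyl)-2,3-dihydro-1-benzofuran-5-carbaldehyde F1, expected mainly as the trans isomer; either diastereomer serves. Dehydrogenation of F1 with DDQ in hot dioxane, by hydride abstraction from the C2–H next to the electron-rich aryl group, comes back to the route at 7.

Step 2.
- Most likely failure: the phenoxide attacks the vinyl terminus (SN2' displacement), or the activated alcohol ionises before substitution, so that the linear ether forms. The two ortho substituents of 4 slow the direct SN2 attack and make this more likely.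
- Fallback: regiocontrol is handed to a catalyst. Setting out from 3, methyl chloroformate and pyridine in CH2Cl2 give rac-methyl 1-(3,4,5-trimethoxyphenyl)prop-2-en-1-yl carbonate F2. Iridium-catalysed allylic etherification of F2 with the sodium phenoxide of 4 ([Ir(cod)Cl]2, racemic phosphoramidite ligand, THF) is branched-selective by nature and comes back to the route at 5.

Step 1.
- Most likely failure: incomplete addition from a degraded vinyl Grignard solution, or acid-induced 1,3-transposition of the hydroxyl group of the product during work-up and chromatography.
- Fallback: the two-carbon unit is brought in as an alkyne. Setting out from 1, ethynylmagnesium bromide in THF gives rac-1-(3,4,5-trimethoxyphenyl)prop-2-yn-1-ol F3, which is less prone to ionisation. Semi-hydrogenation of F3 (H2, Pd/CaCO3 poisoned with Pb(OAc)2, quinoline, EtOAc) comes back to the route at 3.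

## Further compounds

F1 | step 3 | rac-(2,3-trans)-7-methoxy-3-methyl-2-(3,4,5-trimethoxyphenyl)-2,3-dihydro-1-benzofuran-5-carbaldehyde (one enantiomer drawn) | O=Cc1cc(OC)c2O[C@H](c3cc(OC)c(OC)c(OC)c3)[C@@H](C)c2c1
F2 | step 2 | rac-methyl 1-(3,4,5-trimethoxyphenyl)prop-2-en-1-yl carbonate (one enantiomer drawn) | C=C[C@@H](OC(=O)OC)c1cc(OC)c(OC)c(OC)c1
F3 | step 1 | rac-1-(3,4,5-trimethoxyphenyl)prop-2-yn-1-ol (one enantiomer drawn) | C#C[C@@H](O)c1cc(OC)c(OC)c(OC)c1
A1 | alternative 1 | 2-(7-methoxy-1-benzofuran-5-yl)-1,3-dioxolane | COc1cc(C2OCCO2)cc2ccoc12
A2 | alternative 1 | 4,4,5,5-tetramethyl-2-(3,4,5-trimethoxyphenyl)-1,3,2-dioxaborolane | COc1cc(B2OC(C)(C)C(C)(C)O2)cc(OC)c1OC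
A3 | alternative 1 | methyl trifluoromethanesulfonate | COS(=O)(=O)C(F)(F)F
A4 | alternative 1 | 2-[5-(1,3-dioxolan-2-yl)-7-methoxy-3-methyl-2-(3,4,5-trimethoxyphenyl)-2,3-dihydro-1-benzofuran-2-yl]-4,4,5,5-tetramethyl-1,3,2-dioxaborolane, aryl trans to methyl (racemate, one enantiomer drawn) | COc1cc(C2OCCO2)cc2c1O[C@](B1OC(C)(C)C(C)(C)O1)(c1cc(OC)c(OC)c(OC)c1)[C@H]2C
A5 | alternative 2 | pentacarbonyl{methoxy[4-methyl-5-(3,4,5-trimethoxyphenyl)furan-2-yl]methylidene}chromium | O=C=[Cr](=C=O)(=C=O)(=C=O)(=C=O)=C(OC)c1cc(C)c(-c2cc(OC)c(OC)c(OC)c2)o1
A6 | alternative 2 | 3,3-diethoxyprop-1-yne | C#CC(OCC)OCC
A7 | alternative 2 | 5-(diethoxymethyl)-7-methoxy-3-methyl-2-(3,4,5-trimethoxyphenyl)-1-benzofuran-4-ol | CCOC(OCC)c1cc(OC)c2oc(-c3cc(OC)c(OC)c(OC)c3)c(C)c2c1O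
A8 | alternative 3 | methyl 4-hydroxy-3-methoxy-5-[1-(phenylsulfonyl)ethyl]benzoate | COC(=O)c1cc(OC)c(O)c(C(C)S(=O)(=O)c2ccccc2)c1
A9 | alternative 3 | dimethyl(3,4,5-trimethoxybenzyl)sulfonium bromide | C[S+](C)Cc1cc(OC)c(OC)c(OC)c1.[Br-]
A10 | alternative 3 | methyl trans-7-methoxy-3-methyl-2-(3,4,5-trimethoxyphenyl)-2,3-dihydro-1-benzofuran-5-carboxylate (racemate, one enantiomer drawn) | COC(=O)c1cc(OC)c2O[C@H](c3cc(OC)c(OC)c(OC)c3)[C@@H](C)c2c1
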